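The planner of the next run has to pick between two recipes and decide how long each should stand.

| flask | starting material | coupling partner | free catalyst | remark | time |
|---|---|---|---|---|---|
| green | 0.50 M | 0.65 M | 7.4 mM | run made earlier |  |
| Thursday's | 0.50 M | 0.650 M | 11 mM |  | 40 h |
| Sunday's | 0.12 M | 0.650 M | 11 mM |  | 80 h |

- green (time / h: product / %): 1.00: 3.2; 2.00: 5.7; 4.00: 10.5; 8.00: 17.2; 15.0: 23.4

(standard deviation of a reading: 0.3 percentage points)

* the winner by amount of product, in percent of the starting material charged; "neither" if no more than 2 percentage points parts them (Thursday's / Sunday's / neither)
* how much product is there at the end, in percent of the starting material charged: Thursday's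
* how much product is there at the end, in percent of the starting material charged: Sunday's

- in percentages every species weighs as the starting material in it: one spent catalyst counts as two
- reactions considered so far: catalyst intermediate B <-> free catalyst + product; coupling partner + catalyst intermediate A -> catalyst intermediate B; coupling partner -> decomposed reagent; 2 catalyst intermediate B -> spent catalyst; starting material + free catalyst <-> catalyst intermediate A
- no earlier run changes the charge of free catalyst; that part of a forecast is a guess

The green run makes product at 0.0285 h⁻¹, as a fraction of the charge, over its first span and at 0.00886 h⁻¹ over its last. That is a fall of 0.507 powers of ten across the 10.5 h between the midpoints of those spans. So the green readings give, as a reading with their scatter, 20.7 h for D, the decade time, the time in which the product rate of the green flask falls tenfold. If that fall is taken as steady, then after a time t the rate has lost t/D powers of ten, and the product stands short of a ceiling by the fraction of rate still left. The last green reading, 23.4 % at 15.0 h, then puts the green ceiling at 28.8 %.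

No earlier run changes the free catalyst, so scaling the ceiling with it is a guess. Thursday's charge of free catalyst is 1.49 times the green one, which gives Thursday's flask a ceiling of 42.9 %, or 0.214 M of product. That molar ceiling is more than Sunday's whole charge of 0.12 M. The green run has a single charge of starting material, so the ceiling may carry over in percent, which gives Sunday's flask 42.9 %, or in molar terms, which gives it the whole charge, 100 %. This reckoning places Sunday's flask between the two and chooses Sunday's recipe. With the green decade time carried over, which is a guess, a stand of 40 h is 1.93 decades and leaves 1.17 % of the rate, so the decision is to stop Sunday's flask at that time and not at 80 h.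

The forecast, made from the same runs, names Sunday's the winner at 68 % against 40 % for Thursday's, a Thursday's figure lower than this reckoning, and holds for Sunday's that “catalyst death is much weaker, and 80 h is long”.

The simulation gives 34.9 % for Thursday's and 68.1 % for Sunday's, so Sunday's wins.

    catalyst intermediate B ⇌ free catalyst + product (K = 0.320 M, k = 8.81 h⁻¹)
    coupling partner + catalyst intermediate A → catalyst intermediate B (k = 7.21 M⁻¹ h⁻¹)
    coupling partner → decomposed reagent (k = 0.103 h⁻¹)
    2 catalyst intermediate B → spent catalyst (k = 11.0 M⁻¹ h⁻¹)
    starting material + free catalyst ⇌ catalyst intermediate A (K = 6.00 M⁻¹, k = 75.2 M⁻¹ h⁻¹)

Thursday's ends 8 percentage points under the reckoned ceiling. Sunday's flask stands at 68.9 % after 40.0 h and at 68.1 % after 80.0 h. The same reckoning on the neighbour, Thursday's flask read at 10 h, counts 0.483 decades, which is 67.1 % of the ceiling, or 28.8 % of product. That flask holds 26.9 % product, with coupling partner at 24 % of its charge.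

The data were computed with constants of no real substance, noise included.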